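## Retrosynthetic overview

- The strategy rests on the acyclic all-carbon quaternary stereocentre C(CH3)(CH=CH2)(E-CH=CH–chain)(CH2CH2–ring). With its vinyl and alkenyl arms it is a 1,4-diene, the retron of an SN2′ alkenyl transfer to the γ-carbon of a γ,γ-disubstituted allyl phosphate, so the bond from the quaternary carbon to the alkenyl carbon is cut last.
- Ring half (C16): the E-allylic phosphate comes from a terminal alkyne (methylalumination, formaldehyde), the alkyne from a Johnson–Claisen ester, and the Claisen substrate from 3-methylcyclohex-2-enone by asymmetric conjugate reduction, blocking, gem-dimethylation and carbonyl transposition.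
- Chain half (C17): the terminal alkyne comes from a secondary boronic ester by stereoretentive alkynylation. Its four methyl-bearing centres are built from isopropyl pinacol boronate by iterative lithiation–borylation with enantiopure α-stannylethyl benzoates and chloromethyllithium insertions.
- No ring is formed: the cyclohexane ring is present in the purchased enone and is carried through, and the two halves are joined in the last step.

Key step: step 25

Remark (assumption): the antipode of the chiral ligand named in step 1 is taken by analogy with the closest cases; its sense of induction is to be checked on a trial run and the mirror-image ligand used if it is the opposite. In step 25 a trial run settles which antipode of the ligand gives the S quaternary centre.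

Remark: the lithiated benzoates 20 and 22 are numbered where they first form (steps 13 and 14). In steps 15, 18, 19 and 22 the same species is made again in the flask from the stannane by tin–lithium exchange and consumed at once as the homologating reagent.

## Ring half

Step 1
Reactants: 1 3-methylcyclohex-2-en-1-one
Product: 3 (S)-3-methylcyclohexan-1-one, via bis(enol) diphenylsilane 2 (not isolated)
Conditions: CuCl (5 mol %), NaOtBu (5 mol %), (S)-p-Tol-BINAP (5 mol %), Ph2SiH2 (0.55 equiv), toluene, 0 °C to rt; then 1 M HCl, THF, rt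
Reagents that add atoms: none
Why: Asymmetric copper hydride conjugate reduction: the bisphosphine-bound copper hydride adds hydride to the β-carbon from one enone face, the copper enolate is turned over by the silane to the silyl enol ether, and hydrolysis should give the ketone with the S methyl centre set by the ligand.

Step 2
Reactants: 3 (S)-3-methylcyclohexan-1-one
Product: 4 (S)-2-(hydroxymethylidene)-5-methylcyclohexan-1-one
Conditions: HCO2Et, NaH (cat. EtOH), Et2O, 0 °C to rt; aq. HCl
Reagents that add atoms: ethyl formate, CCOC=O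
Why: Claisen-type formylation of the ketone enolate should take place at C6, the α-methylene remote from the ring methyl, and is driven by formation of the stabilised enolate of the hydroxymethylidene ketone.

Step 3
Reactants: 4 (S)-2-(hydroxymethylidene)-5-methylcyclohexan-1-one
Product: 5 (S)-2-[(butylsulfanyl)methylidene]-5-methylcyclohexan-1-one
Conditions: n-BuSH, TsOH·H2O (cat.), benzene, reflux, Dean–Stark trap
Reagents that add atoms: butane-1-thiol, CCCCS
Why: Acid-catalysed addition–elimination of the thiol on the vinylogous acid gives the n-butylthiomethylene blocking group, which closes C6 to enolisation.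

Step 4
Reactants: 5 (S)-2-[(butylsulfanyl)methylidene]-5-methylcyclohexan-1-one
Product: 7 (S)-6-[(butylsulfanyl)methylidene]-2,2,3-trimethylcyclohexan-1-one, via monomethyl ketone 6 (not isolated)
Conditions: KOtBu (3 equiv), MeI (6 equiv), t-BuOH/THF, 0 °C to rt (second charge of base and MeI if 6 persists)
Reagents that add atoms: iodomethane, CI
Why: Enolate alkylation: with C6 blocked only C2 can be deprotonated, so two successive C-methylations should build the gem-dimethyl carbon, while the neighbouring methyl-bearing centre is not enolisable and keeps its configuration.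

Step 5
Reactants: 7 (S)-6-[(butylsulfanyl)methylidene]-2,2,3-trimethylcyclohexan-1-one
Product: 9 (S)-3,3,4-trimethylcyclohex-1-ene-1-carbaldehyde, via allylic alcohol 8 (not isolated)
Conditions: LiAlH4, Et2O, 0 °C; then 1 M HCl, THF, rt
Reagents that add atoms: water, O
Why: 1,2-Hydride reduction of the vinylogous thioester followed by acid-promoted allylic transposition (loss of water to the sulfur-stabilised allyl cation, attack of water at the thio-substituted carbon, loss of the thiol) should give the transposed enal; the methyl centre is remote from the reacting atoms.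

Step 6
Reactants: 9 (S)-3,3,4-trimethylcyclohex-1-ene-1-carbaldehyde
Product: 10 [(S)-3,3,4-trimethylcyclohex-1-en-1-yl]methanol
Conditions: NaBH4, CeCl3·7H2O, MeOH, 0 °C
Reagents that add atoms: none
Why: Luche 1,2-reduction of the enal should give the primary allylic alcohol without conjugate reduction.

Step 7
Reactants: 10 [(S)-3,3,4-trimethylcyclohex-1-en-1-yl]methanol
Product: 12 ethyl 2-[(1S,3S)-2,2,3-trimethyl-6-methylidenecyclohexyl]acetate, via ketene acetal 11 (not isolated)
Conditions: MeC(OEt)3 (6 equiv), EtCO2H (cat.), xylene, 140 °C, EtOH distilled off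
Reagents that add atoms: triethyl orthoacetate, CCOC(C)(OCC)OCC
Why: Johnson–Claisen rearrangement: orthoester exchange and loss of ethanol give the ketene acetal, whose [3,3]-shift forms the C–C bond at the ring carbon and moves the alkene to the exocyclic position; the bond should form anti to the pseudoaxial methyl of the neighbouring gem-dimethyl carbon (the other half-chair would place the incoming carbon syn-diaxial to the ring methyl), which puts the acetate arm trans to the ring methyl (1S).

Step 8
Reactants: 12 ethyl 2-[(1S,3S)-2,2,3-trimethyl-6-methylidenecyclohexyl]acetate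
Product: 13 2-[(1S,3S)-2,2,3-trimethyl-6-methylidenecyclohexyl]ethan-1-ol
Conditions: LiAlH4, Et2O, 0 °C; aq. NaOH work-up
Reagents that add atoms: none
Why: Hydride reduction of the ester to the primary alcohol; the exocyclic alkene and both stereocentres are not touched.

Step 9
Reactants: 13 2-[(1S,3S)-2,2,3-trimethyl-6-methylidenecyclohexyl]ethan-1-ol
Product: 14 2-[(1S,3S)-2,2,3-trimethyl-6-methylidenecyclohexyl]ethyl iodide
Conditions: I2, PPh3, imidazole, CH2Cl2, 0 °C to rt
Reagents that add atoms: iodine, II
Why: Appel-type iodination through the alkoxyphosphonium salt with SN2 displacement at the primary carbon; imidazole buffers the acid so the exocyclic alkene should not migrate.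

Step 10
Reactants: 14 2-[(1S,3S)-2,2,3-trimethyl-6-methylidenecyclohexyl]ethyl iodide
Product: 15 4-[(1S,3S)-2,2,3-trimethyl-6-methylidenecyclohexyl]but-1-yne
Conditions: LiC≡CH·H2NCH2CH2NH2, DMSO, rt
Reagents that add atoms: lithium acetylide–ethylenediamine complex, [Li+].[C-]#C.NCCN
Why: SN2 alkylation of lithium acetylide by the unhindered primary iodide in a dipolar aprotic solvent should give the terminal alkyne.

Step 11
Reactants: 15 4-[(1S,3S)-2,2,3-trimethyl-6-methylidenecyclohexyl]but-1-yne
Product: 17 (E)-3-methyl-5-[(1S,3S)-2,2,3-trimethyl-6-methylidenecyclohexyl]pent-2-en-1-ol, via alkenyl(dimethyl)alane 16 (not isolated)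
Conditions: AlMe3 (2.5 equiv), Cp2ZrCl2 (0.25 equiv), ClCH2CH2Cl, rt; volatiles removed; (CH2O)n, THF, 0 °C to rt; aq. sodium potassium tartrate
Reagents that add atoms: trimethylaluminium, C[Al](C)C; formaldehyde (as paraformaldehyde), C=O
Why: Negishi zirconium-catalysed carboalumination adds methyl and aluminium syn across the terminal alkyne with aluminium on the terminal carbon, and the alkenylalane adds to formaldehyde with retention, so the E-trisubstituted allylic alcohol should result; the 1,1-disubstituted exocyclic alkene is inert to the reagent.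

Step 12
Reactants: 17 (E)-3-methyl-5-[(1S,3S)-2,2,3-trimethyl-6-methylidenecyclohexyl]pent-2-en-1-ol
Product: 18 diethyl (E)-3-methyl-5-[(1S,3S)-2,2,3-trimethyl-6-methylidenecyclohexyl]pent-2-en-1-yl phosphate
Conditions: (EtO)2P(O)Cl, Et3N, DMAP (cat.), CH2Cl2, 0 °C
Reagents that add atoms: diethyl chlorophosphate, CCOP(=O)(Cl)OCC
Why: O-Phosphorylation of the primary allylic alcohol gives the leaving group required for the copper-catalysed allylic substitution, with the alkene geometry unchanged.

## Chain half

Step 13
Reactants: 19 ethyl 2,4,6-triisopropylbenzoate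
Product: 21 (R)-1-(trimethylstannyl)ethyl 2,4,6-triisopropylbenzoate, via lithiated benzoate 20 (not isolated)
Conditions: s-BuLi, (+)-sparteine, Et2O, −78 °C; Me3SnCl, −78 °C to rt; recrystallisation from MeOH
Reagents that add atoms: chlorotrimethylstannane, C[Sn](C)(C)Cl
Why: Sparteine-mediated asymmetric deprotonation removes one enantiotopic α-hydrogen of the O-ethyl group, the configurationally stable organolithium is stannylated with retention, and recrystallisation should bring the stannane to enantiopurity.

Step 14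
Reactants: 19 ethyl 2,4,6-triisopropylbenzoate
Product: 23 (S)-1-(trimethylstannyl)ethyl 2,4,6-triisopropylbenzoate, via lithiated benzoate 22 (not isolated)
Conditions: s-BuLi, (−)-sparteine, Et2O, −78 °C; Me3SnCl, −78 °C to rt; recrystallisation from MeOH
Reagents that add atoms: chlorotrimethylstannane, C[Sn](C)(C)Cl
Why: The same asymmetric deprotonation–stannylation as in step 13 with the mirror-image diamine should give the S stannane.

Step 15
Reactants: 24 2-isopropyl-4,4,5,5-tetramethyl-1,3,2-dioxaborolane; 21 (R)-1-(trimethylstannyl)ethyl 2,4,6-triisopropylbenzoate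
Product: 26 (S)-(3-methylbutan-2-yl)boronic acid pinacol ester, via boronate complex 25 (not isolated)
Conditions: 21 (1.3 equiv), n-BuLi, Et2O, −78 °C (tin–lithium exchange, diamine-free carbenoid 20 formed again); then 24, −78 °C; then rt to 35 °C; aq. NH4Cl work-up
Reagents that add atoms: none
Why: Lithiation–borylation: tin–lithium exchange on 21 gives carbenoid 20 with retention, it adds to boron with retention to form the boronate, and 1,2-migration of the isopropyl group with inversion as the benzoate leaves sets the S centre by reagent control.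

Step 16
Reactants: 26 (S)-(3-methylbutan-2-yl)boronic acid pinacol ester
Product: 28 (R)-(2,3-dimethylbutyl)boronic acid pinacol ester, via chloromethyl boronate 27 (not isolated)
Conditions: BrCH2Cl (1.5 equiv), n-BuLi (1.3 equiv), Et2O, −78 °C to rt
Reagents that add atoms: bromochloromethane, ClCBr
Why: Matteson homologation: chloromethyllithium made in the presence of the boronic ester adds to boron and 1,2-migration with loss of chloride inserts one CH2 with retention at the migrating carbon; limited carbenoid keeps the insertion single.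

Step 17
Reactants: 28 (R)-(2,3-dimethylbutyl)boronic acid pinacol ester
Product: 30 (R)-(3,4-dimethylpentyl)boronic acid pinacol ester, via chloromethyl boronate 29 (not isolated)
Conditions: BrCH2Cl (1.3 equiv), n-BuLi (1.2 equiv), Et2O, −78 °C to rt
Reagents that add atoms: bromochloromethane, ClCBr
Why: A second Matteson homologation inserts the second CH2 by the same boronate formation and 1,2-migration.

Step 18
Reactants: 30 (R)-(3,4-dimethylpentyl)boronic acid pinacol ester; 21 (R)-1-(trimethylstannyl)ethyl 2,4,6-triisopropylbenzoate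
Product: 32 [(2S,5R)-5,6-dimethylheptan-2-yl]boronic acid pinacol ester, via boronate complex 31 (not isolated)
Conditions: 21 (1.3 equiv), n-BuLi, Et2O, −78 °C (tin–lithium exchange to carbenoid 20); then 30, −78 °C; then rt to 35 °C; aq. NH4Cl work-up
Reagents that add atoms: none
Why: Lithiation–borylation as in step 15 (retention at boron–carbon bond formation, inversion in the 1,2-migration of the primary alkyl group) should set the new methyl-bearing centre independently of the remote one.

Step 19
Reactants: 32 [(2S,5R)-5,6-dimethylheptan-2-yl]boronic acid pinacol ester; 21 (R)-1-(trimethylstannyl)ethyl 2,4,6-triisopropylbenzoate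
Product: 34 [(2S,3S,6R)-3,6,7-trimethyloctan-2-yl]boronic acid pinacol ester, via boronate complex 33 (not isolated)
Conditions: 21 (1.5 equiv), n-BuLi, Et2O, −78 °C (tin–lithium exchange to carbenoid 20); then 32, −78 °C; then 35 °C; aq. NH4Cl work-up
Reagents that add atoms: none
Why: Lithiation–borylation with the same carbenoid; the secondary alkyl group migrates with retention of its own configuration and the new centre is set by the carbenoid, which should give the vicinal dimethyl pair by reagent control.

Step 20
Reactants: 34 [(2S,3S,6R)-3,6,7-trimethyloctan-2-yl]boronic acid pinacol ester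
Product: 36 [(2R,3S,6R)-2,3,6,7-tetramethyloctyl]boronic acid pinacol ester, via chloromethyl boronate 35 (not isolated)
Conditions: BrCH2Cl (1.5 equiv), n-BuLi (1.3 equiv), Et2O, −78 °C to rt
Reagents that add atoms: bromochloromethane, ClCBr
Why: Matteson homologation with stereoretentive 1,2-migration of the secondary alkyl group inserts one CH2.

Step 21
Reactants: 36 [(2R,3S,6R)-2,3,6,7-tetramethyloctyl]boronic acid pinacol ester
Product: 38 [(3R,4S,7R)-3,4,7,8-tetramethylnonyl]boronic acid pinacol ester, via chloromethyl boronate 37 (not isolated)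
Conditions: BrCH2Cl (1.3 equiv), n-BuLi (1.2 equiv), Et2O, −78 °C to rt
Reagents that add atoms: bromochloromethane, ClCBr
Why: A second Matteson homologation completes the two-carbon spacer.

Step 22
Reactants: 38 [(3R,4S,7R)-3,4,7,8-tetramethylnonyl]boronic acid pinacol ester; 23 (S)-1-(trimethylstannyl)ethyl 2,4,6-triisopropylbenzoate
Product: 40 [(2R,5R,6S,9R)-5,6,9,10-tetramethylundecan-2-yl]boronic acid pinacol ester, via boronate complex 39 (not isolated)
Conditions: 23 (1.3 equiv), n-BuLi, Et2O, −78 °C (tin–lithium exchange, diamine-free carbenoid 22 formed again); then 38, −78 °C; then rt to 35 °C; aq. NH4Cl work-up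
Reagents that add atoms: none
Why: Lithiation–borylation with the enantiomeric carbenoid 22 (retention in the tin–lithium exchange and at boron, then inversion in the 1,2-migration) should set the last methyl-bearing centre with the opposite spatial sense, as the target requires.

Step 23
Reactants: 40 [(2R,5R,6S,9R)-5,6,9,10-tetramethylundecan-2-yl]boronic acid pinacol ester
Product: 43 (3R,6R,7S,10R)-2-bromo-3,6,7,10,11-pentamethyldodec-1-ene, via bromovinyl boronate 41 (not isolated), via iodo bromo boronic ester 42 (not isolated)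
Conditions: CH2=CHBr, LiN(iPr)2 added to the mixture with 40, THF, −78 °C; then I2, MeOH, −78 °C; NaOMe, MeOH, to rt
Reagents that add atoms: vinyl bromide, C=CBr
Why: Zweifel-type olefination: α-lithiated vinyl bromide is trapped by boron as it forms, iodine activates the alkene so that the secondary alkyl group migrates to carbon with retention, and methoxide-induced anti elimination of boron and iodide should give the 2-bromoalkene.

Step 24
Reactants: 43 (3R,6R,7S,10R)-2-bromo-3,6,7,10,11-pentamethyldodec-1-ene
Product: 44 (3R,6R,7S,10R)-3,6,7,10,11-pentamethyldodec-1-yne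
Conditions: Bu4NF·3H2O, DMF, 60 °C
Reagents that add atoms: none
Why: Fluoride-induced E2 dehydrobromination removes the vinylic hydrogen anti to bromine to give the terminal alkyne; the propargylic centre is not deprotonated under these conditions.

## Coupling

Step 25
Reactants: 18 diethyl (E)-3-methyl-5-[(1S,3S)-2,2,3-trimethyl-6-methylidenecyclohexyl]pent-2-en-1-yl phosphate; 44 (3R,6R,7S,10R)-3,6,7,10,11-pentamethyldodec-1-yne
Product: 46 (3S,4E,6R,9R,10S,13R)-3,6,9,10,13,14-hexamethyl-3-{2-[(1S,3S)-2,2,3-trimethyl-6-methylidenecyclohexyl]ethyl}pentadeca-1,4-diene, via E-alkenyl(diisobutyl)alane 45 (not isolated)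
Conditions: 44 (1.5 equiv), iBu2AlH (1.5 equiv), hexanes, 55 °C; the alane solution added to 18, CuCl2·2H2O (5 mol %), Ag2L2 (2.5 mol %; L = trans-1-(2,6-diisopropylphenyl)-4,5-diphenyl-3-(2-sulfonatophenyl)imidazolidin-2-ylidene), THF, −15 °C; aq. sodium potassium tartrate
Reagents that add atoms: none
Why: syn-Hydroalumination of the terminal alkyne gives the E-alkenylalane, whose alkenyl group passes to the carbene-bound monovalent copper formed from CuCl2·2H2O; the alkenylcopper adds anti to the phosphate at the disubstituted γ-carbon and reductive elimination from the trivalent copper allyl species releases the 1,4-diene with the E geometry retained. The closest known reaction is the NHC–copper-catalysed enantioselective allylic substitution of E-trisubstituted, geranyl-type allylic phosphates with alkenyl(diisobutyl)alanes made in situ from terminal alkynes, which gives quaternary carbons bearing a vinyl and an alkenyl group. No ring is closed. The new quaternary centre (S) is set by the chiral bidentate sulfonate–carbene copper catalyst, the ligand antipode being the one that delivers the alkenyl group to the face giving S. The step needs SN2′ over SN2 regioselectivity and alkenyl over isobutyl transfer; the carbene–copper catalyst and the faster transfer of the sp2 group from aluminium secure these, and both partners have defined E geometry. The existing stereocentres lie at the carbon next to the alkene in the nucleophile and four bonds from the γ-carbon in the electrophile, so catalyst control should dominate, and the exocyclic methylene has no leaving group and stays untouched.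

## Compound list

1 | 3-methylcyclohex-2-en-1-one | CC1=CC(=O)CCC1 | starting material
2 | bis{[(3S)-3-methylcyclohex-1-en-1-yl]oxy}diphenylsilane | C[C@@H]1C=C(O[Si](c2ccccc2)(c2ccccc2)OC2=C[C@@H](C)CCC2)CCC1 | intermediate
3 | (S)-3-methylcyclohexan-1-one | O=C1CCC[C@H](C)C1 | intermediate
4 | (S)-2-(hydroxymethylidene)-5-methylcyclohexan-1-one | O=C1C(=CO)CC[C@H](C)C1 | intermediate
5 | (S)-2-[(butylsulfanyl)methylidene]-5-methylcyclohexan-1-one | O=C1C(=CSCCCC)CC[C@H](C)C1 | intermediate
6 | (3S)-6-[(butylsulfanyl)methylidene]-2,3-dimethylcyclohexan-1-one (C2 epimers) | O=C1C(=CSCCCC)CC[C@H](C)C1C | intermediate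
7 | (S)-6-[(butylsulfanyl)methylidene]-2,2,3-trimethylcyclohexan-1-one | O=C1C(=CSCCCC)CC[C@H](C)C1(C)C | intermediate
8 | (3S)-6-[(butylsulfanyl)methylidene]-2,2,3-trimethylcyclohexan-1-ol (carbinol epimers) | OC1C(=CSCCCC)CC[C@H](C)C1(C)C | intermediate
9 | (S)-3,3,4-trimethylcyclohex-1-ene-1-carbaldehyde | O=CC1=CC(C)(C)[C@@H](C)CC1 | intermediate
10 | [(S)-3,3,4-trimethylcyclohex-1-en-1-yl]methanol | OCC1=CC(C)(C)[C@@H](C)CC1 | intermediate
11 | (S)-1-{[(1-ethoxyethenyl)oxy]methyl}-3,3,4-trimethylcyclohex-1-ene | C=C(OCC)OCC1=CC(C)(C)[C@@H](C)CC1 | intermediate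
12 | ethyl 2-[(1S,3S)-2,2,3-trimethyl-6-methylidenecyclohexyl]acetate | CCOC(=O)C[C@H]1C(=C)CC[C@H](C)C1(C)C | intermediate
13 | 2-[(1S,3S)-2,2,3-trimethyl-6-methylidenecyclohexyl]ethan-1-ol | OCC[C@H]1C(=C)CC[C@H](C)C1(C)C | intermediate
14 | 2-[(1S,3S)-2,2,3-trimethyl-6-methylidenecyclohexyl]ethyl iodide | ICC[C@H]1C(=C)CC[C@H](C)C1(C)C | intermediate
15 | 4-[(1S,3S)-2,2,3-trimethyl-6-methylidenecyclohexyl]but-1-yne | C#CCC[C@H]1C(=C)CC[C@H](C)C1(C)C | intermediate
16 | dimethyl{(E)-2-methyl-4-[(1S,3S)-2,2,3-trimethyl-6-methylidenecyclohexyl]but-1-en-1-yl}alane | C[Al](C)/C=C(\C)CC[C@H]1C(=C)CC[C@H](C)C1(C)C | intermediate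
17 | (E)-3-methyl-5-[(1S,3S)-2,2,3-trimethyl-6-methylidenecyclohexyl]pent-2-en-1-ol | OC/C=C(\C)CC[C@H]1C(=C)CC[C@H](C)C1(C)C | intermediate
18 | diethyl (E)-3-methyl-5-[(1S,3S)-2,2,3-trimethyl-6-methylidenecyclohexyl]pent-2-en-1-yl phosphate | CCOP(=O)(OCC)OC/C=C(\C)CC[C@H]1C(=C)CC[C@H](C)C1(C)C | intermediate
19 | ethyl 2,4,6-triisopropylbenzoate | CCOC(=O)c1c(C(C)C)cc(C(C)C)cc1C(C)C | starting material
20 | (R)-1-lithioethyl 2,4,6-triisopropylbenzoate | [Li][C@@H](OC(=O)c1c(C(C)C)cc(C(C)C)cc1C(C)C)C | intermediate
21 | (R)-1-(trimethylstannyl)ethyl 2,4,6-triisopropylbenzoate | C[Sn](C)(C)[C@@H](OC(=O)c1c(C(C)C)cc(C(C)C)cc1C(C)C)C | intermediate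
22 | (S)-1-lithioethyl 2,4,6-triisopropylbenzoate | [Li][C@H](OC(=O)c1c(C(C)C)cc(C(C)C)cc1C(C)C)C | intermediate
23 | (S)-1-(trimethylstannyl)ethyl 2,4,6-triisopropylbenzoate | C[Sn](C)(C)[C@H](OC(=O)c1c(C(C)C)cc(C(C)C)cc1C(C)C)C | intermediate
24 | 2-isopropyl-4,4,5,5-tetramethyl-1,3,2-dioxaborolane | CC(C)B1OC(C)(C)C(C)(C)O1 | starting material
25 | lithium (isopropyl)[(R)-1-(2,4,6-triisopropylbenzoyloxy)ethyl]pinacolatoborate | CC(C)[B-]1(OC(C)(C)C(C)(C)O1)[C@@H](OC(=O)c2c(C(C)C)cc(C(C)C)cc2C(C)C)C.[Li+] | intermediate
26 | (S)-(3-methylbutan-2-yl)boronic acid pinacol ester | CC1(C)OB([C@@H](C)C(C)C)OC1(C)C | intermediate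
27 | lithium (chloromethyl)[(S)-3-methylbutan-2-yl]pinacolatoborate | ClC[B-]1(OC(C)(C)C(C)(C)O1)[C@@H](C)C(C)C.[Li+] | intermediate
28 | (R)-(2,3-dimethylbutyl)boronic acid pinacol ester | CC1(C)OB(C[C@@H](C)C(C)C)OC1(C)C | intermediate
29 | lithium (chloromethyl)[(R)-2,3-dimethylbutyl]pinacolatoborate | ClC[B-]1(OC(C)(C)C(C)(C)O1)C[C@@H](C)C(C)C.[Li+] | intermediate
30 | (R)-(3,4-dimethylpentyl)boronic acid pinacol ester | CC1(C)OB(CC[C@@H](C)C(C)C)OC1(C)C | intermediate
31 | lithium [(R)-3,4-dimethylpentyl][(R)-1-(2,4,6-triisopropylbenzoyloxy)ethyl]pinacolatoborate | CC(C)[C@H](C)CC[B-]1(OC(C)(C)C(C)(C)O1)[C@@H](OC(=O)c2c(C(C)C)cc(C(C)C)cc2C(C)C)C.[Li+] | intermediate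
32 | [(2S,5R)-5,6-dimethylheptan-2-yl]boronic acid pinacol ester | CC1(C)OB([C@@H](C)CC[C@@H](C)C(C)C)OC1(C)C | intermediate
33 | lithium [(2S,5R)-5,6-dimethylheptan-2-yl][(R)-1-(2,4,6-triisopropylbenzoyloxy)ethyl]pinacolatoborate | CC(C)[C@H](C)CC[C@H](C)[B-]1(OC(C)(C)C(C)(C)O1)[C@@H](OC(=O)c2c(C(C)C)cc(C(C)C)cc2C(C)C)C.[Li+] | intermediate
34 | [(2S,3S,6R)-3,6,7-trimethyloctan-2-yl]boronic acid pinacol ester | CC1(C)OB([C@@H](C)[C@@H](C)CC[C@@H](C)C(C)C)OC1(C)C | intermediate
35 | lithium (chloromethyl)[(2S,3S,6R)-3,6,7-trimethyloctan-2-yl]pinacolatoborate | ClC[B-]1(OC(C)(C)C(C)(C)O1)[C@@H](C)[C@@H](C)CC[C@@H](C)C(C)C.[Li+] | intermediate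
36 | [(2R,3S,6R)-2,3,6,7-tetramethyloctyl]boronic acid pinacol ester | CC1(C)OB(C[C@@H](C)[C@@H](C)CC[C@@H](C)C(C)C)OC1(C)C | intermediate
37 | lithium (chloromethyl)[(2R,3S,6R)-2,3,6,7-tetramethyloctyl]pinacolatoborate | ClC[B-]1(OC(C)(C)C(C)(C)O1)C[C@@H](C)[C@@H](C)CC[C@@H](C)C(C)C.[Li+] | intermediate
38 | [(3R,4S,7R)-3,4,7,8-tetramethylnonyl]boronic acid pinacol ester | CC1(C)OB(CC[C@@H](C)[C@@H](C)CC[C@@H](C)C(C)C)OC1(C)C | intermediate
39 | lithium [(3R,4S,7R)-3,4,7,8-tetramethylnonyl][(S)-1-(2,4,6-triisopropylbenzoyloxy)ethyl]pinacolatoborate | CC(C)[C@H](C)CC[C@H](C)[C@H](C)CC[B-]1(OC(C)(C)C(C)(C)O1)[C@H](OC(=O)c2c(C(C)C)cc(C(C)C)cc2C(C)C)C.[Li+] | intermediate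
40 | [(2R,5R,6S,9R)-5,6,9,10-tetramethylundecan-2-yl]boronic acid pinacol ester | CC1(C)OB([C@H](C)CC[C@@H](C)[C@@H](C)CC[C@@H](C)C(C)C)OC1(C)C | intermediate
41 | lithium (1-bromoethenyl)[(2R,5R,6S,9R)-5,6,9,10-tetramethylundecan-2-yl]pinacolatoborate | C=C(Br)[B-]1(OC(C)(C)C(C)(C)O1)[C@H](C)CC[C@@H](C)[C@@H](C)CC[C@@H](C)C(C)C.[Li+] | intermediate
42 | [(3R,6R,7S,10R)-2-bromo-1-iodo-3,6,7,10,11-pentamethyldodecan-2-yl]boronic acid pinacol ester (C2 epimers) | ICC(Br)(B1OC(C)(C)C(C)(C)O1)[C@H](C)CC[C@@H](C)[C@@H](C)CC[C@@H](C)C(C)C | intermediate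
43 | (3R,6R,7S,10R)-2-bromo-3,6,7,10,11-pentamethyldodec-1-ene | C=C(Br)[C@H](C)CC[C@@H](C)[C@@H](C)CC[C@@H](C)C(C)C | intermediate
44 | (3R,6R,7S,10R)-3,6,7,10,11-pentamethyldodec-1-yne | C#C[C@H](C)CC[C@@H](C)[C@@H](C)CC[C@@H](C)C(C)C | intermediate
45 | diisobutyl[(1E,3R,6R,7S,10R)-3,6,7,10,11-pentamethyldodec-1-en-1-yl]alane | CC(C)C[Al](CC(C)C)/C=C/[C@H](C)CC[C@@H](C)[C@@H](C)CC[C@@H](C)C(C)C | intermediate
46 | (3S,4E,6R,9R,10S,13R)-3,6,9,10,13,14-hexamethyl-3-{2-[(1S,3S)-2,2,3-trimethyl-6-methylidenecyclohexyl]ethyl}pentadeca-1,4-diene (CNP0132765.1) | C=C[C@@](C)(/C=C/[C@H](C)CC[C@@H](C)[C@@H](C)CC[C@@H](C)C(C)C)CC[C@H]1C(=C)CC[C@H](C)C1(C)C | target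

## Step count and risks

Total step count: 25. Longest linear sequence: 13 steps (steps 1–12 and 25, from 3-methylcyclohex-2-en-1-one); the chain branch runs 12 steps from ethyl 2,4,6-triisopropylbenzoate.

**Step 25.** Catalyst control at the prochiral γ-carbon may be incomplete, or part of the material may react in the SN2 sense. Either would leave an isomeric hydrocarbon, in the first case the epimer at the quaternary carbon, that cannot be separated from the target. The fallback sets the centre by reagent and substrate control, setting out from allylic alcohol 17 and alkyne 44. Sharpless epoxidation of 17 (Ti(OiPr)4, D-(−)-diethyl tartrate, t-BuOOH, 4 Å sieves, CH2Cl2, −20 °C) should give [(2R,3R)-3-methyl-3-{2-[(1S,3S)-2,2,3-trimethyl-6-methylidenecyclohexyl]ethyl}oxiran-2-yl]methanol F1. Alkyne 44 is deprotonated with n-BuLi and transmetalated with Et2AlCl (toluene, 0 °C) to diethyl[(3R,6R,7S,10R)-3,6,7,10,11-pentamethyldodec-1-yn-1-yl]alane F2. This should open the epoxy alcohol at its tertiary carbon with inversion (organoaluminium opening of 2,3-epoxy alcohols at C3) to give (2S,3R)-3-methyl-3-[(3R,6R,7S,10R)-3,6,7,10,11-pentamethyldodec-1-yn-1-yl]-5-[(1S,3S)-2,2,3-trimethyl-6-methylidenecyclohexyl]pentane-1,2-diol F3, a polar compound from which stereoisomers can be removed by chromatography. Sodium in liquid ammonia (trans-selective dissolving-metal reduction) gives (2S,3R)-3-methyl-3-[(1E,3R,6R,7S,10R)-3,6,7,10,11-pentamethyldodec-1-en-1-yl]-5-[(1S,3S)-2,2,3-trimethyl-6-methylidenecyclohexyl]pentane-1,2-diol F4. Thiocarbonyldiimidazole converts it into the cyclic thionocarbonate of that diol F5, and P(OMe)3 at reflux (Corey–Winter olefination) turns the two diol carbons into the vinyl group and comes back to the route at 46.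

**Step 7.** Bond formation at the ring carbon beside the gem-dimethyl carbon may be slow at 140 °C or show poor facial selectivity, giving the cis epimer or alkene migration products. The fallback delivers the carbon by a [2,3]-shift at −78 °C through a tighter five-membered transition state, setting out from allylic alcohol 10. KH and Bu3SnCH2I in THF give tributyl({[(S)-3,3,4-trimethylcyclohex-1-en-1-yl]methoxy}methyl)stannane F6. n-BuLi in THF at −78 °C (tin–lithium exchange, Still–Wittig rearrangement) should give [(1S,3S)-2,2,3-trimethyl-6-methylidenecyclohexyl]methanol F7. Tf2O and pyridine give [(1S,3S)-2,2,3-trimethyl-6-methylidenecyclohexyl]methyl trifluoromethanesulfonate F8, which is displaced by lithiated 1-(trimethylsilyl)propyne (n-BuLi, THF, −78 °C) to give trimethyl{4-[(1S,3S)-2,2,3-trimethyl-6-methylidenecyclohexyl]but-1-yn-1-yl}silane F9. K2CO3 in MeOH removes the silyl group and comes back to the route at 15.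

**Step 4.** The second C-methylation, which makes a quaternary carbon next to the methyl-bearing carbon, may stall, or O-methylation of the hindered enolate may take over. The fallback installs both methyl groups before blocking by using the regiodefined enolate that step 1 already delivers, setting out from bis(enol) silane 2 before its hydrolysis. MeI with tetrabutylammonium difluorotriphenylsilicate (fluoride-promoted enol silane alkylation) should give (2R,3S)-2,3-dimethylcyclohexan-1-one F10, whose C2 configuration is of no consequence. Me3SiCl, NaI and Et3N in MeCN give the more substituted enol ether trimethyl{[(S)-2,3-dimethylcyclohex-1-en-1-yl]oxy}silane F11. MeLi then MeI (regiospecific enolate alkylation) gives (S)-2,2,3-trimethylcyclohexan-1-one F12. Formylation under the conditions of step 2, now possible only at C6, gives (S)-6-(hydroxymethylidene)-2,2,3-trimethylcyclohexan-1-one F13, and butane-1-thiol with TsOH as in step 3 comes back to the route at 7.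

## Further compounds

F1 | step 25 | [(2R,3R)-3-methyl-3-{2-[(1S,3S)-2,2,3-trimethyl-6-methylidenecyclohexyl]ethyl}oxiran-2-yl]methanol | OC[C@H]1O[C@]1(C)CC[C@H]2C(=C)CC[C@H](C)C2(C)C
F2 | step 25 | diethyl[(3R,6R,7S,10R)-3,6,7,10,11-pentamethyldodec-1-yn-1-yl]alane | CC[Al](CC)C#C[C@H](C)CC[C@@H](C)[C@@H](C)CC[C@@H](C)C(C)C
F3 | step 25 | (2S,3R)-3-methyl-3-[(3R,6R,7S,10R)-3,6,7,10,11-pentamethyldodec-1-yn-1-yl]-5-[(1S,3S)-2,2,3-trimethyl-6-methylidenecyclohexyl]pentane-1,2-diol | OC[C@@H](O)[C@@](C)(C#C[C@H](C)CC[C@@H](C)[C@@H](C)CC[C@@H](C)C(C)C)CC[C@H]1C(=C)CC[C@H](C)C1(C)C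
F4 | step 25 | (2S,3R)-3-methyl-3-[(1E,3R,6R,7S,10R)-3,6,7,10,11-pentamethyldodec-1-en-1-yl]-5-[(1S,3S)-2,2,3-trimethyl-6-methylidenecyclohexyl]pentane-1,2-diol | OC[C@@H](O)[C@@](C)(/C=C/[C@H](C)CC[C@@H](C)[C@@H](C)CC[C@@H](C)C(C)C)CC[C@H]1C(=C)CC[C@H](C)C1(C)C
F5 | step 25 | cyclic thionocarbonate (1,3-dioxolane-2-thione) of diol F4 | S=C1OC[C@@H](O1)[C@@](C)(/C=C/[C@H](C)CC[C@@H](C)[C@@H](C)CC[C@@H](C)C(C)C)CC[C@H]2C(=C)CC[C@H](C)C2(C)C
F6 | step 7 | tributyl({[(S)-3,3,4-trimethylcyclohex-1-en-1-yl]methoxy}methyl)stannane | CCCC[Sn](CCCC)(CCCC)COCC1=CC(C)(C)[C@@H](C)CC1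
F7 | step 7 | [(1S,3S)-2,2,3-trimethyl-6-methylidenecyclohexyl]methanol | OC[C@H]1C(=C)CC[C@H](C)C1(C)C
F8 | step 7 | [(1S,3S)-2,2,3-trimethyl-6-methylidenecyclohexyl]methyl trifluoromethanesulfonate | FC(F)(F)S(=O)(=O)OC[C@H]1C(=C)CC[C@H](C)C1(C)C
F9 | step 7 | trimethyl{4-[(1S,3S)-2,2,3-trimethyl-6-methylidenecyclohexyl]but-1-yn-1-yl}silane | C[Si](C)(C)C#CCC[C@H]1C(=C)CC[C@H](C)C1(C)C
F10 | step 4 | (2R,3S)-2,3-dimethylcyclohexan-1-one | O=C1CCC[C@H](C)[C@H]1C
F11 | step 4 | trimethyl{[(S)-2,3-dimethylcyclohex-1-en-1-yl]oxy}silane | C[Si](C)(C)OC1=C(C)[C@@H](C)CCC1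
F12 | step 4 | (S)-2,2,3-trimethylcyclohexan-1-one | O=C1CCC[C@H](C)C1(C)C
F13 | step 4 | (S)-6-(hydroxymethylidene)-2,2,3-trimethylcyclohexan-1-one | O=C1C(=CO)CC[C@H](C)C1(C)C
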